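**Retrosynthetic overview**

- (+)-Gmelinol ⇐ convex-face hydride reduction of a bicyclic C7′ hemiketal. This closes the second ring (C7′–O–C9) by attack of the 9-OH on an electrophilic benzylic carbon and sets the endo aryl group.
- Hemiketal ⇐ benzylic oxidation ⇐ hydroboration of a 4-benzylidene-3-hydroxy-3-(hydroxymethyl)-2-aryloxolane (sets C8′).
- Oxolane ⇐ Sharpless mono-epoxidation of a C2-symmetric (E,E)-dienediol with in-situ 5-endo opening of the benzylic epoxide by the 9′-OH. The epoxide acts as an 8-hydroxylated quinone-methide equivalent of an 8–8′ dimer; this forms the first ring (C7–O–C9′) and sets C7, C8 and the tertiary OH.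
- Dienediol ⇐ alane reduction ⇐ double Stobbe condensation of veratraldehyde (2×) with diethyl succinate (the succinate C2–C3 bond is the 8–8′ bond).
- Ring order: C7–O–C9′ ring in step 3, C7′–O–C9 ring in steps 5–6.

Assumption: the given SMILES defines (+)-gmelinol as the (1S,2R,5R,6R) isomer (aryl next to the tertiary OH exo, the other aryl endo); lignan numbering (C7/C8/C9, primed for the half without OH) and Ar = 3,4-dimethoxyphenyl are used in the explanations.

**Step 1**
Reactants: 1 3,4-dimethoxybenzaldehyde (veratraldehyde, 2.2 equiv); 2 diethyl succinate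
Product: 4 (2E,3E)-2,3-bis(3,4-dimethoxybenzylidene)succinic acid, via Stobbe half-ester 3 (not isolated)
Conditions: t-BuOK (3 equiv), t-BuOH, reflux, dark; then aq. HCl
Reagents that add atoms: none
Why: Double Stobbe condensation – each succinate CH2 undergoes aldol addition, γ-lactonisation and E1cB ring opening, which gives the thermodynamically preferred E-arylidene (aryl anti to carboxyl) at both ends and converts both esters into free carboxyls.

**Step 2**
Reactants: 4 (2E,3E)-2,3-bis(3,4-dimethoxybenzylidene)succinic acid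
Product: 5 (2E,3E)-2,3-bis(3,4-dimethoxybenzylidene)butane-1,4-diol
Conditions: LiAlH4/AlCl3 (3:1, AlH3), THF, 0 °C; Rochelle salt work-up
Reagents that add atoms: none
Why: Alane reduction of carboxylic acids to primary alcohols – electrophilic AlH3 reduces CO2H rapidly in a 1,2-sense and does not add hydride to the conjugated C=C, so both E-alkenes survive and no stereocentre is involved.

**Step 3**
Reactants: 5 (2E,3E)-2,3-bis(3,4-dimethoxybenzylidene)butane-1,4-diol
Product: 7 (2R,3S,4Z)-2-(3,4-dimethoxyphenyl)-4-(3,4-dimethoxybenzylidene)-3-(hydroxymethyl)oxolan-3-ol, via epoxy diol 6 (not isolated)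
Conditions: Ti(OiPr)4 (1.1 equiv), L-(+)-DET (1.3 equiv), t-BuOOH (1.05 equiv), 4 Å MS, CH2Cl2, −25 → 0 °C; neutral aqueous work-up (no protic acid)
Reagents that add atoms: tert-butyl hydroperoxide, CC(C)(C)OO
Why: Proposed new method: Sharpless asymmetric epoxidation of one of the two homotopic allylic alcohols of C2-symmetric 5 (closest known reaction types: Katsuki–Sharpless epoxidation of (E)-2-substituted 3-arylallyl alcohols and Ti(OiPr)4-mediated C3-selective opening of 2,3-epoxy alcohols) gives with L-(+)-DET the (2S,3S)-epoxide 6, whose Ti-activated benzylic C7–O bond is opened in situ by the δ-hydroxyl O9′ in a 5-endo, anti fashion, so that C8 (S) keeps the oxygen as the tertiary OH and C7 is inverted to R with its aryl group cis to that OH (the same isomer is also the preferred one if the opening is SN1-like), and the first ring arises by the same O9′→C7 benzylic etherification as in the biosynthesis.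

**Step 4**
Reactants: 7 (2R,3S,4Z)-2-(3,4-dimethoxyphenyl)-4-(3,4-dimethoxybenzylidene)-3-(hydroxymethyl)oxolan-3-ol
Product: 9 (2R,3S,4R)-2-(3,4-dimethoxyphenyl)-4-[(R)-(3,4-dimethoxyphenyl)(hydroxy)methyl]-3-(hydroxymethyl)oxolan-3-ol, via C7′ borane 8 (not isolated)
Conditions: BH3·THF (4 equiv), THF, 0 °C → rt; then 3 M NaOH, 30% H2O2, 0 °C
Reagents that add atoms: hydrogen peroxide, OO
Why: Hydroboration–oxidation – boron adds to the less substituted benzylic carbon C7′ (also remote from both allylic C–O bonds) and hydrogen to C8′ in a syn fashion from the ring face that carries the small tertiary OH (anti to CH2OH, and the only face from which the tertiary alkoxyborane can deliver B–H through a five-membered oxaborolane), which sets C8′ (4R, H cis to the tertiary OH) and C7′ (R), and H2O2/NaOH replaces boron by OH with retention.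

**Step 5**
Reactants: 9 (2R,3S,4R)-2-(3,4-dimethoxyphenyl)-4-[(R)-(3,4-dimethoxyphenyl)(hydroxy)methyl]-3-(hydroxymethyl)oxolan-3-ol
Product: 11 (1S,2R,5S)-2,6-bis(3,4-dimethoxyphenyl)-3,7-dioxabicyclo[3.3.0]octane-1,6-diol (C6 hemiketal anomers), via hydroxy ketone 10 (not isolated)
Conditions: activated MnO2 (15 equiv), CH2Cl2, rt
Reagents that add atoms: none
Why: Chemoselective MnO2 oxidation of the electron-rich benzylic secondary alcohol (primary and tertiary alkyl alcohols and the benzylic ether are inert) gives aryl ketone 10, whose γ-hydroxyl O9 adds to the benzylic carbonyl carbon to close the second, necessarily cis-fused ring as hemiketal 11 – the C7′–O9 bond of the biosynthetic ring closure at the ketone oxidation level – with no new fixed stereocentre because the C7′ anomers equilibrate.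

**Step 6**
Reactants: 11 (1S,2R,5S)-2,6-bis(3,4-dimethoxyphenyl)-3,7-dioxabicyclo[3.3.0]octane-1,6-diol
Product: 13 (+)-gmelinol, (1S,2R,5R,6R)-2,6-bis(3,4-dimethoxyphenyl)-3,7-dioxabicyclo[3.3.0]octan-1-ol, via oxocarbenium ion 12 (not isolated)
Conditions: Et3SiH (5 equiv), BF3·OEt2 (1.5 equiv), CH2Cl2, −78 → −40 °C; aq. NaHCO3
Reagents that add atoms: none
Why: Ionic hydrogenation of a hemiketal (Et3SiH/Lewis acid) – BF3 ionises 11 to the aryl-stabilised oxocarbenium ion 12 (an O-alkyl quinone-methide equivalent) and the silane delivers hydride to its convex (exo) face, syn to H8′ and the bridgehead OH, which forces the C7′ aryl group endo (6R), while the low temperature keeps the other benzylic ether and the tertiary alcohol intact.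

**Compound list**

1 | 3,4-dimethoxybenzaldehyde (veratraldehyde) | COc1ccc(C=O)cc1OC | starting material
2 | diethyl succinate | CCOC(=O)CCC(=O)OCC | starting material
3 | (E)-4-(3,4-dimethoxyphenyl)-3-(ethoxycarbonyl)but-3-enoic acid (Stobbe half-ester, present as its potassium salt) | CCOC(=O)/C(CC(=O)O)=C/c1ccc(OC)c(OC)c1 | intermediate
4 | (2E,3E)-2,3-bis(3,4-dimethoxybenzylidene)succinic acid | COc1ccc(/C=C(C(=O)O)\C(C(=O)O)=C/c2ccc(OC)c(OC)c2)cc1OC | intermediate
5 | (2E,3E)-2,3-bis(3,4-dimethoxybenzylidene)butane-1,4-diol | COc1ccc(/C=C(CO)\C(CO)=C/c2ccc(OC)c(OC)c2)cc1OC | intermediate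
6 | [(2S,3S)-3-(3,4-dimethoxyphenyl)-2-[(1Z)-1-(3,4-dimethoxyphenyl)-3-hydroxyprop-1-en-2-yl]oxiran-2-yl]methanol | OC[C@@]1(O[C@H]1c2ccc(OC)c(OC)c2)\C(CO)=C/c3ccc(OC)c(OC)c3 | intermediate
7 | (2R,3S,4Z)-2-(3,4-dimethoxyphenyl)-4-(3,4-dimethoxybenzylidene)-3-(hydroxymethyl)oxolan-3-ol | COc1ccc([C@H]2OC/C(=C/c3ccc(OC)c(OC)c3)[C@]2(O)CO)cc1OC | intermediate
8 | [(R)-(3,4-dimethoxyphenyl)[(3S,4S,5R)-5-(3,4-dimethoxyphenyl)-4-hydroxy-4-(hydroxymethyl)oxolan-3-yl]methyl]borane (drawn with free hydroxyls; B–O bound in the flask) | COc1ccc([C@H]2OC[C@H]([C@@H](B)c3ccc(OC)c(OC)c3)[C@]2(O)CO)cc1OC | intermediate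
9 | (2R,3S,4R)-2-(3,4-dimethoxyphenyl)-4-[(R)-(3,4-dimethoxyphenyl)(hydroxy)methyl]-3-(hydroxymethyl)oxolan-3-ol | COc1ccc([C@H]2OC[C@H]([C@@H](O)c3ccc(OC)c(OC)c3)[C@]2(O)CO)cc1OC | intermediate
10 | (3,4-dimethoxyphenyl)[(3S,4S,5R)-5-(3,4-dimethoxyphenyl)-4-hydroxy-4-(hydroxymethyl)oxolan-3-yl]methanone | COc1ccc([C@H]2OC[C@H](C(=O)c3ccc(OC)c(OC)c3)[C@]2(O)CO)cc1OC | intermediate
11 | (1S,2R,5S)-2,6-bis(3,4-dimethoxyphenyl)-3,7-dioxabicyclo[3.3.0]octane-1,6-diol (hemiketal at C6 = C7′, both anomers) | COc1ccc([C@H]2OC[C@@H]3C(O)(c4ccc(OC)c(OC)c4)OC[C@]23O)cc1OC | intermediate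
12 | oxocarbenium ion of 11 (C7′=O9+, aryl-stabilised) | COc1ccc([C@H]2OC[C@@H]3C(c4ccc(OC)c(OC)c4)=[O+]C[C@]23O)cc1OC | intermediate
13 | (+)-gmelinol, (1S,2R,5R,6R)-2,6-bis(3,4-dimethoxyphenyl)-3,7-dioxabicyclo[3.3.0]octan-1-ol | COc1ccc([C@H]2OC[C@@H]3[C@H](c4ccc(OC)c(OC)c4)OC[C@]23O)cc1OC | target

**Step count and risks**

Total step count: 6. Longest linear sequence: 6 steps (1 + 2 → 13).

The three steps most likely to fail are steps 3, 4 and 6.

Step 3 (asymmetric epoxidation with in-situ 5-endo cyclisation). The free diol may inhibit the titanium complex, a second epoxidation may compete, or the tertiary allylic C8–O bond may ionise. The fallback sets out from 5 and separates the two events, with a reagent-controlled instead of a hydroxyl-directed oxidation. Shi dioxirane epoxidation (fructose-type chiral ketone of the enantiomeric series that gives the (2S,3S)-epoxide, Oxone, K2CO3, pH 10.5 buffer, MeCN/DMM, 0 °C) gives epoxy diol 6, now isolated (no new compound: F0). Compound 6 is then cyclised on its own with catalytic Ti(OiPr)4 or PPTS in CH2Cl2, and the route is rejoined at 7.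

Step 4 (face selectivity of the hydroboration). The fallback sets out from 7 and closes the second ring first. A 5-endo-trig iodoetherification (I2, NaHCO3, MeCN, 0 °C) adds O9 to the benzylic C7′ and iodine to C8′ and gives the bridgehead iodide F1. Radical deiodination (Bu3SnH, AIBN, toluene, 80 °C) can only give the cis-fused bicycle and leads to 7′-epi-gmelinol F2. DDQ in wet CH2Cl2 then abstracts hydride from the benzylic ether carbon that has no β-hydroxyl (C7′), and water capture returns the route at hemiketal 11; step 6 then corrects C7′.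

Step 6 (stereoselective hemiketal reduction; possible acid-induced dehydration or over-reduction). The fallback sets out from triol 9 and avoids the oxidation/reduction pair. TsCl (1.05 equiv) in pyridine at 0 °C gives the primary tosylate F3. On warming to 60 °C (or with NaH in THF) the C7′ hydroxyl displaces the tosylate in a 5-exo-tet Williamson closure, with retention at C7′ (set R by the syn hydroboration), and the route is rejoined directly at 13.

**Further compounds**

F0 | step 3 | none | none
F1 | step 4 | 8′-iodo-7′-epi-gmelinol (iodine on the ring-fusion carbon C8′ cis to the OH, both aryl groups exo) | COc1ccc([C@H]2OC[C@]3(I)[C@@H](c4ccc(OC)c(OC)c4)OC[C@]23O)cc1OC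
F2 | step 4 | 7′-epi-gmelinol, (1S,2R,5R,6S)-2,6-bis(3,4-dimethoxyphenyl)-3,7-dioxabicyclo[3.3.0]octan-1-ol | COc1ccc([C@H]2OC[C@@H]3[C@@H](c4ccc(OC)c(OC)c4)OC[C@]23O)cc1OC
F3 | step 6 | primary p-toluenesulfonate of 9 (C9–OTs) | COc1ccc([C@H]2OC[C@H]([C@@H](O)c3ccc(OC)c(OC)c3)[C@]2(O)COS(=O)(=O)c4ccc(C)cc4)cc1OC
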